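## Retrosynthetic overview

1. Ring numbering: C1 = C(OH)CH3, C2 = CHBr, C3 = CH2, C4 = CH(side chain), C5 and C6 = CH2. The last C–C bond is made by a Heck coupling between the vinyl group of (S)-linalool (bought stereocentre) and an (E)-vinyl iodide on C4, which is unmasked from a vinylsilane.
2. The cyclohexane is not closed as a six-membered ring. It comes from a seven-membered 1-boracyclohept-2-ene boronate ("ate") complex, with B between C1 and C6 and C1=C2 inside the ring. Br+ at C2 triggers the 1,2-shift of C6 from B to C1, boron leaves the ring (7→6), and C–B oxidation gives C1–OH.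
3. Enabling feature: in the target the equatorial C2–Br bond is antiperiplanar to the ring bond C1–C6, while C1–O is cis (gauche) to Br. This is the imprint of an anti addition of C6 and Br across a ring-(Z) C1=C2 alkenylboronate. C4, with its alkenyl group equatorial, relays its configuration to C1 and C2 through a chair-like transition state.
4. The acyclic precursor ((Z)-2-iodoalkene plus primary alkyl-Bpin) comes from a Z-selective iodo-Wittig reaction on an aldehyde. Its C4 centre is set by Rh-catalysed asymmetric 1,4-addition of a β-silyl alkenylboronate to an (E)-enoate made by cross-metathesis.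
5. Order of ring formation: the temporary boracycle (7) first, then the carbocycle (6) in the same flask. There is no other ring.

Key step: step 6

Assumption: (S)-(+)-linalool of high enantiomeric purity is taken as a purchasable chiral-pool compound; its carbinol centre is not touched in the route.

## Route

Step 1
Reactants: 1 1-(trimethylsilyl)propyne
Product: 2 4,4,5,5-tetramethyl-2-[(Z)-1-(trimethylsilyl)prop-1-en-2-yl]-1,3,2-dioxaborolane (B trans to Si, CH3 cis to Si)
Conditions: B2pin2, CuCl (cat.), NaOt-Bu (cat.), P(p-tol)3 (cat.), MeOH (2 equiv), THF, rt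
Reagents that add atoms: bis(pinacolato)diboron, CC1(C)OB(OC1(C)C)B1OC(C)(C)C(C)(C)O1
Why: Copper-catalysed protoboration of a silylalkyne (syn-borylcupration, then protonolysis by MeOH) should place copper on the silicon-bearing carbon and boron on the methyl-bearing carbon, so that B and Si end up trans, the geometry that later puts the diene chain trans to the ring.

Step 2
Reactants: 3 2-(but-3-en-1-yl)-4,4,5,5-tetramethyl-1,3,2-dioxaborolane; 4 isopropyl acrylate
Product: 5 isopropyl (E)-5-(4,4,5,5-tetramethyl-1,3,2-dioxaborolan-2-yl)pent-2-enoate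
Conditions: Hoveyda–Grubbs II (cat.), CH2Cl2, 40 °C, 4 in excess
Reagents that add atoms: none
Why: Olefin cross-metathesis of an unhindered terminal alkene with an acrylate should give the (E)-enoate selectively, and the alkyl-Bpin group is inert to the catalyst.

Step 3
Reactants: 5 isopropyl (E)-5-(Bpin)pent-2-enoate; 2 (Z)-alkenylboronate
Product: 6 isopropyl (3S,4E)-4-methyl-3-[2-(4,4,5,5-tetramethyl-1,3,2-dioxaborolan-2-yl)ethyl]-5-(trimethylsilyl)pent-4-enoate
Conditions: [RhCl(C2H4)2]2 (cat.), (R)-BINAP (cat.), aq KOH (substoichiometric), 1,4-dioxane, 50 °C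
Reagents that add atoms: none
Why: Hayashi–Miyaura reaction (Rh-catalysed asymmetric 1,4-addition of an alkenylboron reagent to an (E)-enoate), in which only the sp2 C–B bond of 2 transmetalates, the alkene geometry is retained, and (R)-BINAP is expected, by analogy with the usual sense of induction for (E)-enoates, to deliver the alkenyl group to the Si face of C3 and so set the (S) centre that becomes ring C4.

Step 4
Reactants: 6 isopropyl ester
Product: 7 (3S,4E)-4-methyl-3-[2-(4,4,5,5-tetramethyl-1,3,2-dioxaborolan-2-yl)ethyl]-5-(trimethylsilyl)pent-4-enal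
Conditions: DIBAL-H (1.1 equiv), CH2Cl2, −78 °C; Rochelle salt
Reagents that add atoms: none
Why: Partial ester reduction with DIBAL-H stops at the tetrahedral aluminate at low temperature, the stereocentre is β to the carbonyl and not at risk, and alkyl-Bpin and the vinylsilane are not reduced.

Step 5
Reactants: 7 aldehyde
Product: 8 2-[(3S,5Z)-6-iodo-3-[(1E)-1-(trimethylsilyl)prop-1-en-2-yl]hept-5-en-1-yl]-4,4,5,5-tetramethyl-1,3,2-dioxaborolane
Conditions: EtPPh3I, n-BuLi, THF; I2, −78 °C; NaHMDS, −20 °C; then 7, −78 °C
Reagents that add atoms: ethyltriphenylphosphonium iodide, CC[P+](c1ccccc1)(c1ccccc1)c1ccccc1.[I-]; iodine, II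
Why: Stork–Zhao-type Wittig olefination with (1-iodoethylidene)triphenylphosphorane is kinetically Z-selective and should place iodine cis to the chain, the only geometry from which the boracycle of step 6 can close.

Step 6
Reactants: 8 (Z)-vinyl iodide / alkyl-Bpin
Product: 12 (1R,2S,4S)-2-bromo-1-methyl-4-[(1E)-1-(trimethylsilyl)prop-1-en-2-yl]cyclohexan-1-ol, via alkenyllithium 9 (not isolated), via cyclic boronate complex 10 (not isolated), via bromoboronic ester 11 (not isolated)
Conditions: t-BuLi (2.1 equiv), THF/Et2O, −78 °C, high dilution; NBS (1.05 equiv), THF, −78 °C; then 30% H2O2, pH 7 phosphate buffer, 0 °C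
Reagents that add atoms: N-bromosuccinimide, O=C1CCC(=O)N1Br; hydrogen peroxide, OO
Why: Proposed new method: iodine–lithium exchange should give the configurationally stable (Z)-alkenyllithium 9, whose carbanion adds to the tethered Bpin to form the seven-membered boronate complex 10; NBS then brominates the electron-rich C1=C2 bond at C2, C6 (the only carbon ligand on boron besides the alkenyl carbon) shifts from B to C1 anti to the breaking C1–Br bond of the bromonium ion to give 11, and buffered peroxide replaces boron by OH with retention. The closest known reaction types are the Zweifel olefination (halogen-induced 1,2-metallate shift of alkenylboronate complexes, also intramolecular) and the ring-contracting 1,2-metallate rearrangements of cyclic alkenylboronate complexes with an exocyclic alkene; new are the endocyclic alkene and the oxidation of the β-bromoboronic ester in place of its elimination. The boracycle closes by addition of C1 to trigonal boron (seven-membered, feasible only because B and C3 are cis on C1=C2), and the cyclohexane closes by the 1,2-shift itself, which expels boron from the ring (7→6). C1 and C2 are fixed stereospecifically: anti addition of C6 and Br across the ring-(Z) alkene leaves Br antiperiplanar to C1–C6 and boron cis to Br, hence the cis-bromohydrin after retentive oxidation. Their sense relative to C4 should come from a chair-like transition state with the bulky alkenylsilane equatorial, which leads to the all-cis array C1–O/C2–Br/C4–C with Br, CH3 and the side chain equatorial. The step needs exchange and ring closure to outrun attack of t-BuLi or of a second molecule at boron (fast exchange at −78 °C, high dilution), bromination of the boronate alkene before the vinylsilane (anionic complex, one equivalent of NBS), and oxidation before loss of B and Br (cis B/Br on a six-membered ring cannot become antiperiplanar, and no alkoxide base is present).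

Step 7
Reactants: 12 vinylsilane bromohydrin
Product: 13 (1R,2S,4S)-2-bromo-4-[(1E)-1-iodoprop-1-en-2-yl]-1-methylcyclohexan-1-ol
Conditions: NIS, 2,6-lutidine (cat.), (CF3)2CHOH, 0 °C
Reagents that add atoms: N-iodosuccinimide, O=C1CCC(=O)N1I
Why: Electrophilic ipso-iododesilylation of a vinylsilane (β-silyl cation) in hexafluoroisopropanol should proceed with retention of the (E) geometry, and no other alkene is present.

Step 8
Reactants: 13 (E)-vinyl iodide; 14 (S)-(+)-linalool
Product: 15 (1R,2S,4S)-2-bromo-4-[(2E,4E,6S)-6-hydroxy-6,10-dimethylundeca-2,4,9-trien-2-yl]-1-methylcyclohexan-1-ol (target)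
Conditions: Pd(OAc)2 (cat.), n-Bu4NCl, K2CO3, DMF, 45 °C (Jeffery conditions), 14 in excess
Reagents that add atoms: none
Why: Heck reaction of a vinyl iodide with the monosubstituted alkene of a tertiary allylic alcohol, in which carbopalladation occurs at the terminal carbon and β-hydride elimination can only go towards the new bond (the carbinol carbon bears no H), so the (E,E)-diene should form without touching any stereocentre, the trisubstituted alkene or the unactivated secondary bromide.

## Compound list

1 | 1-(trimethylsilyl)propyne | CC#C[Si](C)(C)C | starting material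
2 | 4,4,5,5-tetramethyl-2-[(Z)-1-(trimethylsilyl)prop-1-en-2-yl]-1,3,2-dioxaborolane | C/C(B1OC(C)(C)C(C)(C)O1)=C\[Si](C)(C)C | intermediate
3 | 2-(but-3-en-1-yl)-4,4,5,5-tetramethyl-1,3,2-dioxaborolane | C=CCCB1OC(C)(C)C(C)(C)O1 | starting material
4 | isopropyl acrylate | C=CC(=O)OC(C)C | starting material
5 | isopropyl (E)-5-(4,4,5,5-tetramethyl-1,3,2-dioxaborolan-2-yl)pent-2-enoate | CC(C)OC(=O)/C=C/CCB1OC(C)(C)C(C)(C)O1 | intermediate
6 | isopropyl (3S,4E)-4-methyl-3-[2-(Bpin)ethyl]-5-(trimethylsilyl)pent-4-enoate | C[Si](C)(C)/C=C(\C)[C@H](CC(=O)OC(C)C)CCB1OC(C)(C)C(C)(C)O1 | intermediate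
7 | (3S,4E)-4-methyl-3-[2-(Bpin)ethyl]-5-(trimethylsilyl)pent-4-enal | C[Si](C)(C)/C=C(\C)[C@H](CC=O)CCB1OC(C)(C)C(C)(C)O1 | intermediate
8 | 2-[(3S,5Z)-6-iodo-3-[(1E)-1-(trimethylsilyl)prop-1-en-2-yl]hept-5-en-1-yl]-4,4,5,5-tetramethyl-1,3,2-dioxaborolane | C[Si](C)(C)/C=C(\C)[C@H](C/C=C(\I)C)CCB1OC(C)(C)C(C)(C)O1 | intermediate
9 | (Z)-alkenyllithium derived from 8 (Li in place of I, cis to the chain) | C[Si](C)(C)/C=C(\C)[C@H](C/C=C(\[Li])C)CCB1OC(C)(C)C(C)(C)O1 | intermediate
10 | lithium salt of the spirocyclic boronate complex: 1-boracyclohept-2-ene (B1, C2(CH3)=C3, (S)-C5 bearing the alkenylsilane) with pinacolate on boron | [Li+].C[Si](C)(C)/C=C(\C)[C@H]1CC[B-]2(OC(C)(C)C(C)(C)O2)C(C)=CC1 | intermediate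
11 | 2-[(1S,2S,4S)-2-bromo-1-methyl-4-[(1E)-1-(trimethylsilyl)prop-1-en-2-yl]cyclohexyl]-4,4,5,5-tetramethyl-1,3,2-dioxaborolane | C[Si](C)(C)/C=C(\C)[C@H]1CC[C@@](C)(B2OC(C)(C)C(C)(C)O2)[C@@H](Br)C1 | intermediate
12 | (1R,2S,4S)-2-bromo-1-methyl-4-[(1E)-1-(trimethylsilyl)prop-1-en-2-yl]cyclohexan-1-ol | C[Si](C)(C)/C=C(\C)[C@H]1CC[C@@](C)(O)[C@@H](Br)C1 | intermediate
13 | (1R,2S,4S)-2-bromo-4-[(1E)-1-iodoprop-1-en-2-yl]-1-methylcyclohexan-1-ol | I/C=C(\C)[C@H]1CC[C@@](C)(O)[C@@H](Br)C1 | intermediate
14 | (S)-(+)-linalool | CC(C)=CCC[C@](C)(O)C=C | starting material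
15 | (1R,2S,4S)-2-bromo-4-[(2E,4E,6S)-6-hydroxy-6,10-dimethylundeca-2,4,9-trien-2-yl]-1-methylcyclohexan-1-ol | CC(C)=CCC[C@](C)(O)/C=C/C=C(\C)[C@H]1CC[C@@](C)(O)[C@@H](Br)C1 | target

## Step count and risk

Total step count: 8. Longest linear sequence: 7 (steps 2–8, from 3 and 4).

Steps most likely to fail:

**Step 6 (Proposed new method).**
- What may go wrong: the alkenyllithium may bind boron of a second molecule instead of closing the seven-membered ring. The facial preference in the shift may be weak. Boron and bromine may be lost together by syn-elimination during the oxidation.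
- Fallback, from 8 back to 12: 8 is closed by an intramolecular B-alkyl Suzuki–Miyaura coupling (Pd(OAc)2/RuPhos, K3PO4, toluene/H2O). Here a seven-membered palladacycle contracts by reductive elimination to trimethyl[(E)-2-[(1S)-4-methylcyclohex-3-en-1-yl]prop-1-en-1-yl]silane F1.
- mCPBA epoxidises the more electron-rich ring alkene to (4S)-1-methyl-4-[(E)-1-(trimethylsilyl)prop-1-en-2-yl]-7-oxabicyclo[4.1.0]heptane F2 (both epoxide diastereomers).
- Dilute aqueous acid opens both epoxides in the trans-diaxial sense (Fürst–Plattner rule) to the single (1R,2R,4S)-1-methyl-4-[(E)-1-(trimethylsilyl)prop-1-en-2-yl]cyclohexane-1,2-diol F3.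
- Sulfonyl diimidazole/NaH converts it into the trans-fused cyclic sulfate of this diol F4.
- LiBr opens the sulfate at the secondary carbon with inversion, and aqueous H2SO4 cleaves the tertiary sulfate monoester to give 12.

**Step 3.**
- What may go wrong: transmetalation of the hindered trisubstituted alkenylboronate may be slow, protodeboronation may compete, and enantiofacial control on the acyclic enoate may be insufficient.
- Fallback, from 2 and 3 back to 6, with auxiliary control in place of catalysis: purchased 4-benzyloxazolidin-2-one, its enantiomer chosen for the face required to give the (3S)-adduct, is acylated with acryloyl chloride to 3-acryloyl-4-benzyloxazolidin-2-one F5.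
- Cross-metathesis with 3 gives 4-benzyl-3-[(E)-5-(Bpin)pent-2-enoyl]oxazolidin-2-one F6.
- 2 is converted with NaOH/I2 (retention) into [(E)-2-iodoprop-1-en-1-yl]trimethylsilane F7. This is turned into the alkenylmagnesium/copper reagent (t-BuLi; MgBr2·OEt2; CuBr·SMe2).
- The reagent adds to the chelated s-cis imide F6, anti to the benzyl group, to give the (3S)-adduct imide F8.
- Ti(Oi-Pr)4 in i-PrOH transesterifies F8 to 6 and releases the auxiliary.

**Step 5.**
- What may go wrong: Z selectivity may erode and iodine may be lost from the ylide (des-iodo alkene). The (E)-iodide cannot close the boracycle.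
- Fallback, from 7 back to 9: CBr4/PPh3 gives the 1,1-dibromoalkene 2-[(3S)-6,6-dibromo-3-[(1E)-1-(trimethylsilyl)prop-1-en-2-yl]hex-5-en-1-yl]-4,4,5,5-tetramethyl-1,3,2-dioxaborolane F9.
- A Pd-catalysed Negishi methylation (Me2Zn, PdCl2(DPEphos)) replaces selectively the less hindered bromine trans to the chain. This gives the (Z)-vinyl bromide 2-[(3S,5Z)-6-bromo-3-[(1E)-1-(trimethylsilyl)prop-1-en-2-yl]hept-5-en-1-yl]-4,4,5,5-tetramethyl-1,3,2-dioxaborolane F10.
- Bromine–lithium exchange with t-BuLi at −78 °C delivers 9, and step 6 continues from there.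

## Further compounds

F1 | step 6 | trimethyl[(E)-2-[(1S)-4-methylcyclohex-3-en-1-yl]prop-1-en-1-yl]silane | C[Si](C)(C)/C=C(\C)[C@H]1CCC(C)=CC1
F2 | step 6 | (4S)-1-methyl-4-[(E)-1-(trimethylsilyl)prop-1-en-2-yl]-7-oxabicyclo[4.1.0]heptane (both epoxide diastereomers) | C[Si](C)(C)/C=C(\C)[C@H]1CCC2(C)OC2C1
F3 | step 6 | (1R,2R,4S)-1-methyl-4-[(E)-1-(trimethylsilyl)prop-1-en-2-yl]cyclohexane-1,2-diol | C[Si](C)(C)/C=C(\C)[C@H]1CC[C@@](C)(O)[C@H](O)C1
F4 | step 6 | trans-fused cyclic sulfate (1,3,2-dioxathiolane 2,2-dioxide) of diol F3 | C[Si](C)(C)/C=C(\C)[C@H]1CC[C@@]2(C)OS(=O)(=O)O[C@@H]2C1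
F5 | step 3 | 3-acryloyl-4-benzyloxazolidin-2-one (one enantiomer; the SMILES of F5, F6 and F8 omit the configuration of the auxiliary) | O=C1OCC(Cc2ccccc2)N1C(=O)C=C
F6 | step 3 | 4-benzyl-3-[(E)-5-(4,4,5,5-tetramethyl-1,3,2-dioxaborolan-2-yl)pent-2-enoyl]oxazolidin-2-one | O=C1OCC(Cc2ccccc2)N1C(=O)/C=C/CCB3OC(C)(C)C(C)(C)O3
F7 | step 3 | [(E)-2-iodoprop-1-en-1-yl]trimethylsilane | C/C(I)=C\[Si](C)(C)C
F8 | step 3 | 4-benzyl-3-[(3S,4E)-4-methyl-3-[2-(Bpin)ethyl]-5-(trimethylsilyl)pent-4-enoyl]oxazolidin-2-one | O=C1OCC(Cc2ccccc2)N1C(=O)C[C@H](CCB3OC(C)(C)C(C)(C)O3)/C(C)=C/[Si](C)(C)C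
F9 | step 5 | 2-[(3S)-6,6-dibromo-3-[(1E)-1-(trimethylsilyl)prop-1-en-2-yl]hex-5-en-1-yl]-4,4,5,5-tetramethyl-1,3,2-dioxaborolane | C[Si](C)(C)/C=C(\C)[C@H](CC=C(Br)Br)CCB1OC(C)(C)C(C)(C)O1
F10 | step 5 | 2-[(3S,5Z)-6-bromo-3-[(1E)-1-(trimethylsilyl)prop-1-en-2-yl]hept-5-en-1-yl]-4,4,5,5-tetramethyl-1,3,2-dioxaborolane | C[Si](C)(C)/C=C(\C)[C@H](C/C=C(\Br)C)CCB1OC(C)(C)C(C)(C)O1
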